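If target and isomer of the product exchange quickly against the length of a run, one member opened, then a late ratio of the two measures a balance set by temperature, not a speed.

| setting | beta | theta | alder | ash | elm | maple |
|---|---|---|---|---|---|---|
| solid substrate | 20 mM | 20 mM | 20 mM | 20 mM | 20 mM | 20 mM |
| reagent | 0.53 equiv | 2.1 equiv | 1.05 equiv | 1.05 equiv | 1.05 equiv | 1.05 equiv |
| temperature | 15 °C | 48 °C | 60 °C | 30 °C | 0 °C |  |
| remark | run made earlier | run made earlier |  |  |  | at 0 °C until 8.0 min, from then on at 60 °C |
| time |  |  | 40 min | 40 min | 40 min | 40 min |

| run | time / min | target / % | isomer of the product / % | solid substrate / % |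
|---|---|---|---|---|
| beta | 30.0 | 0.7 | 1.8 | 93.1 |
| beta | 60.0 | 0.2 | 4.0 | 89.1 |
| beta | 120 | 1.8 | 9.8 | 82.0 |
| beta | 180 | 2.0 | 16.1 | 76.5 |
| beta | 360 | 2.3 | 29.2 | 61.4 |
| theta | 15.0 | 0.4 | 1.5 | 96.3 |
| theta | 25.0 | 0.3 | 3.2 | 94.3 |
| theta | 50.0 | 1.0 | 8.6 | 87.3 |
| theta | 80.0 | 2.7 | 14.0 | 80.9 |

(scatter of a reading: 0.5 percentage points)

- at the start none of the solid substrate is in solution
- what has only dissolved of solid substrate counts as not reacted
- a reading or a percentage of target counts all its forms, free or not

1. the best flask by share of target in all that became target or isomer of the product; "all alike" if 1.5 percentage points covers them all (alder / ash / elm / maple / all alike)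
2. share of target in all that became target or isomer of the product, alder
3. share of target in all that became target or isomer of the product, ash
4. share of target in all that became target or isomer of the product, elm
5. share of target in all that became target or isomer of the product, maple

She compared rates at one moment in the beta run. Between 180 min and 360 min, isomer of the product rose from 16.1% to 29.2% while target stayed near 2.3%, so she took target to be passing on as fast as it formed. She read the ratio of isomer to target as 12.7 at the end of beta and 5.19 at the end of theta. A second member objected that the two runs differ in reagent as well. She answered that a balance between target and isomer contains no reagent term.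

The meeting then took both ratios as balances under thermodynamic control. From them it read the exchange heat, the gas constant times the logarithm of the two ratios' quotient, divided by the difference of their reciprocal absolute temperatures: 20.9 kJ mol⁻¹. This gives a balance share of target of 20.4% at 60 °C, 10.8% at 30 °C and 4.65% at 0 °C.

The second member asked how the comparison drifts. The beta share read 28.0% at 30.0 min, though with target at 0.7% against a scatter of 0.5 percentage points, and 7.30% at the end. The next beta reading, at 60.0 min, gave 4.76%, so the early shares were weak evidence. On that evidence the meeting still supposed that the share starts high and falls towards balance, and that the fall may be slower in the cold. Its own reckoning therefore set alder at 20.4%, ash at 10.8%, and maple with alder, since maple spends 32.0 min at 60 °C, more than the 8.0 min before the change. It expected elm above 4.65% by an unread amount and put its guess on elm.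

The forecast differs. It gave 13.5% for alder, 13% for ash, 13% for elm (6% to 21%) and 13.5% for maple, with the verdict all alike. Its ground was a pooled share of target of about 15% in beta up to 120 min and about 14% across theta, “despite a 33 °C and fourfold reagent difference”.

The simulation gave 24.4% for alder, 12.0% for ash, 70.9% for elm and 24.4% for maple, so the best flask is elm.

    starting material ⇌ reactive form (K = 0.780, k = 0.00800 s⁻¹, Ea = 80.0 kJ mol⁻¹, ΔH = −50.0 kJ mol⁻¹)
    reagent + reactive form → target (k = 0.0540 L mol⁻¹ s⁻¹, Ea = 54.0 kJ mol⁻¹)
    solid substrate ⇌ starting material, rate k3*(cs3 - [starting material]) while solid is left; crystals form when [starting material] > cs3 (solubility = 1.30 mM, k = 8.70 × 10⁻⁴ s⁻¹)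
    target ⇌ isomer of the product (K = 31.0, k = 4.10 × 10⁻⁴ s⁻¹, Ea = 93.0 kJ mol⁻¹, ΔH = −29.0 kJ mol⁻¹)
    crystals ⇌ target, rate k5*(cs5 - [target]) while solid is left; crystals form when [target] > cs5 (solubility = 3.80 mM, k = 0.00550 s⁻¹)
    (constants at 0 °C)

In ash, the relaxation half-life of the exchange by this step alone, both ways together, is 0.440 min, short against 40 min, and the share of 12.0% lies near the reckoned 10.8%. Elm stands at 70.9%, far above its reckoned 4.65%, and left for 400 min it reads 11.6%. The neighbouring flask repeats ash at 55 °C. The same exchange heat gives it a balance share of 18.6%, and the flask gave 21.6%.

The data stem from a simulated flask with constants of no real substance.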